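The route rests on cutting C9–C10 (bisabolane numbering) inside the 1,3-anti C8-hydroxy/C10-angeloyloxy array. This array hangs from the C7=C14 methylene on the epoxycyclohexane ring. The key step is a reagent-controlled boron aldol. The (−)-Ipc2B enolate of the fully decorated ring methyl enone (C8 ketone, C9 methyl) adds to a non-enolisable C10–C13 aldehyde, which unites both halves and sets C10 in one operation. The resulting β-hydroxy enone is the natural substrate for an Evans–Tishchenko reduction with (Z)-2-methylbut-2-enal. That reduction sets C8 anti and places the angelate on O10 alone. The enone derives from (R)-carvone, whose stereocentre relays all ring stereochemistry.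

Key step: step 11

Remark: bisabolane numbering is used throughout. The ring is C1 (OAc), C2 (OAng), C3 (methyl-bearing oxirane carbon), C4 (oxirane CH), C5 (CH2) and C6 (CH bearing the side chain). The chain is C7(=C14H2), C8, C9, C10, C11(CH3)2, and On is the oxygen on Cn. (R)-Carvone, angelic acid and 2-methylbut-3-en-2-ol are taken as commercial.

Step 1
Reactants: 1 (R)-(−)-carvone
Product: 3 (5S,6S)-6-hydroxy-2-methyl-5-(prop-1-en-2-yl)cyclohex-2-en-1-one (trans-6-hydroxycarvone; C1-OH anti to the isopropenyl group), via lithium dienolate 2 (not isolated)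
Conditions: LiN(iPr)2 (LDA), THF, −78 °C; 2-(phenylsulfonyl)-3-phenyloxaziridine, −78 °C; AcOH quench
Reagents that add atoms: 2-(phenylsulfonyl)-3-phenyloxaziridine, O=S(=O)(c1ccccc1)N1OC1c1ccccc1
Why: Kinetic deprotonation of the alpha-prime CH2 (C1) gives cross-conjugated dienolate 2, and the Davis enolate hydroxylation transfers oxygen to the face anti to the adjacent C6 isopropenyl group, so the C1 hydroxyl should emerge trans (equatorial).

Step 2
Reactants: 3 trans-6-hydroxycarvone
Product: 4 (1R,6S)-3-methyl-2-oxo-6-(prop-1-en-2-yl)cyclohex-3-en-1-yl acetate (cis-6-acetoxycarvone; OAc syn to the isopropenyl group)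
Conditions: PPh3, DIAD, AcOH, toluene, 0 °C to rt
Reagents that add atoms: acetic acid, CC(=O)O
Why: The Mitsunobu reaction displaces the activated, carbonyl-flanked equatorial C1 oxygen by SN2 inversion under essentially neutral conditions, so the contra-steric axial acetate is set and installed in one operation without epimerising the alpha-acyloxy ketone.

Step 3
Reactants: 4 cis-6-acetoxycarvone
Product: 5 (1R,2S,6S)-2-hydroxy-3-methyl-6-(prop-1-en-2-yl)cyclohex-3-en-1-yl acetate (C2-OH, C1-OAc and C6-isopropenyl all cis)
Conditions: NaBH4, CeCl3·7H2O, MeOH, −78 °C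
Reagents that add atoms: none
Why: In the Luche 1,2-reduction hydride attacks axially from the face opposite the axial C1 acetate (the steric and Felkin-type biases agree, as in carvone to cis-carveol), which gives the pseudo-equatorial C2 alcohol cis to the acetate and the isopropenyl group, and the low temperature suppresses acetyl migration.

Step 4
Reactants: 5 all-cis allylic alcohol
Product: 6 (1R,2R,3R,4S,6S)-2-hydroxy-1-methyl-4-(prop-1-en-2-yl)-7-oxabicyclo[4.1.0]heptan-3-yl acetate (oxirane oxygen cis to OH, OAc and isopropenyl)
Conditions: VO(acac)2 (2 mol %), t-BuOOH (decane), CH2Cl2, 0 °C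
Reagents that add atoms: tert-butyl hydroperoxide, CC(C)(C)OO
Why: In the vanadium-catalysed hydroxyl-directed epoxidation the peroxide is bound to the metal held on O2, so oxygen is delivered to the C3=C4 face syn to the alcohol (setting C3 and C4), and the remote, undirected isopropenyl group is left alone.

Step 5
Reactants: 6 epoxy alcohol; 7 angelic acid ((Z)-2-methylbut-2-enoic acid)
Product: 9 (1S,2R,3R,4S,6S)-3-acetoxy-1-methyl-4-(prop-1-en-2-yl)-7-oxabicyclo[4.1.0]heptan-2-yl (Z)-2-methylbut-2-enoate (C2 angelate), via mixed anhydride 8 (not isolated)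
Conditions: 7, 2,4,6-trichlorobenzoyl chloride, Et3N, toluene, rt; then 6, 75 °C (no nucleophilic catalyst)
Reagents that add atoms: none
Why: Yamaguchi-type mixed-anhydride acylation without a nucleophilic catalyst is the established way to transfer an angeloyl group without Z to E isomerisation, and the cis arrangement of O2 and the oxirane rules out Payne rearrangement, so no stereocentre is touched.

Step 6
Reactants: 9 C2 angelate
Product: 10 enal, (1S,2R,3R,4S,6S)-3-acetoxy-1-methyl-4-(3-oxoprop-1-en-2-yl)-7-oxabicyclo[4.1.0]heptan-2-yl (Z)-2-methylbut-2-enoate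
Conditions: SeO2, 1,4-dioxane, 70 °C
Reagents that add atoms: selenium dioxide, O=[Se]=O
Why: The Riley allylic oxidation (ene reaction, [2,3]-shift, then further oxidation) should pick the methyl group of the only electron-rich alkene left, because C3=C4 is already an oxirane and the angelate alkene is electron-poor.

Step 7
Reactants: 10 enal
Product: 11 allylic alcohol, the 4-(3-hydroxybut-1-en-2-yl) analogue of 10 (both C8 epimers)
Conditions: MeMgBr, THF, −78 °C; AcOH quench at −78 °C
Reagents that add atoms: methylmagnesium bromide, C[Mg]Br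
Why: Grignard 1,2-addition is chemoselective for the aldehyde over the esters and the oxirane at −78 °C and brings in C9, and the C8 epimer mixture does not matter because the next step removes that centre.

Step 8
Reactants: 11 allylic alcohol
Product: 12 ring methyl enone, (1S,2R,3R,4S,6S)-3-acetoxy-1-methyl-4-(3-oxobut-1-en-2-yl)-7-oxabicyclo[4.1.0]heptan-2-yl (Z)-2-methylbut-2-enoate
Conditions: Dess–Martin periodinane, CH2Cl2, 0 °C to rt
Reagents that add atoms: none
Why: Dess–Martin oxidation converts both C8 epimers into the single methyl enone under near-neutral conditions that spare the oxirane, the esters and the Z-alkene.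

Step 9
Reactants: 13 2-methylbut-3-en-2-ol
Product: 14 triethyl[(2-methylbut-3-en-2-yl)oxy]silane
Conditions: Et3SiOTf, 2,6-lutidine, CH2Cl2, 0 °C
Reagents that add atoms: triethylsilyl triflate, CC[Si](CC)(CC)OS(=O)(=O)C(F)(F)F
Why: The silyl triflate silylates the tertiary alcohol, and the triethylsilyl group should survive the aldol and the samarium step yet leave under buffered fluoride.

Step 10
Reactants: 14 silyl ether
Product: 16 2-methyl-2-(triethylsilyloxy)propanal, via ozonide 15 (not isolated)
Conditions: O3, CH2Cl2, −78 °C; Me2S, −78 °C to rt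
Reagents that add atoms: ozone, [O-][O+]=O
Why: Ozonolysis with reductive work-up cleaves the vinyl group through ozonide 15 to the alpha-quaternary, non-enolisable aldehyde that carries C10–C13.

Step 11
Reactants: 12 ring methyl enone; 16 2-methyl-2-(triethylsilyloxy)propanal
Product: 19 (10R)-β-hydroxy enone, the 4-[(5R)-5-hydroxy-6-methyl-3-oxo-6-(triethylsilyloxy)hept-1-en-2-yl] analogue of 12, via enol borinate 17 (not isolated), via boron aldolate 18 (not isolated)
Conditions: (−)-Ipc2BCl (1.3 equiv), Et3N, Et2O, −78 to 0 °C; 16 (3 equiv), −78 to −20 °C; pH 7 buffer/MeOH, then SiO2 (peroxide-free work-up)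
Reagents that add atoms: none
Why: (−)-Ipc2BCl/Et3N converts the only enolisable position of 12 (the C9 methyl, since C7 is sp2 and bears no hydrogen) into enol borinate 17, which adds to aldehyde 16 through a cyclic boron-bound transition state to give aldolate 18, forming C9–C10 and joining the C1–C9 ring half to the C10–C13 half. The closest known reaction type is the diisopinocampheylboron-mediated asymmetric aldol of methyl ketones used for late fragment unions. No ring is closed. The new stereocentre C10 is controlled by the isopinocampheyl ligands: the (−)-reagent, made from (+)-α-pinene, directs methyl-ketone enolates to the Re face of the aldehyde, which corresponds to (10R), while the ring stereocentres are insulated by the sp2 C7, so any (10S) product is a separable diastereomer. Chemoselectivity is secured in four ways: 16 has a quaternary alpha carbon and can neither enolise nor self-condense, the acetate and angelates are not enolised by the chloroborane/amine pair, the oxirane oxygen lies on the crowded all-cis face beside the electron-withdrawing C2 acyloxy group, and only a slight excess of borane is used with a peroxide-free work-up to spare the enone. The product carries the C8 ketone and the free O10 exactly as the hydride relay of step 14 requires.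

Step 12
Reactants: 7 angelic acid
Product: 20 (Z)-2-methylbut-2-en-1-ol
Conditions: LiAlH4, Et2O, 0 °C; aqueous work-up
Reagents that add atoms: none
Why: Hydride reduction of the carboxylic acid proceeds by 1,2-attack and leaves the Z-trisubstituted alkene untouched.

Step 13
Reactants: 20 (Z)-2-methylbut-2-en-1-ol
Product: 21 (Z)-2-methylbut-2-enal
Conditions: MnO2 (activated), Et2O, 0 °C, dark; filtered, dried over 4 Å sieves and used at once as a solution
Reagents that add atoms: none
Why: Heterogeneous, neutral MnO2 oxidation of the allylic alcohol avoids the acid or nucleophile catalysis that would isomerise the Z-enal to the E-isomer.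

Step 14
Reactants: 19 (10R)-β-hydroxy enone; 21 (Z)-2-methylbut-2-enal
Product: 23 (8R,10R)-8-hydroxy-10-angeloyloxy-11-triethylsilyloxy compound (the target with O11 silylated), via hemiacetal 22 (not isolated)
Conditions: SmI2 (0.3 equiv) premixed with 21 (5 equiv), THF, −10 °C, dark; then 19
Reagents that add atoms: none
Why: In the Evans–Tishchenko reduction O10 adds to 21 to give samarium-bound hemiacetal 22, whose C–H is delivered intramolecularly to the C8 ketone activated by trivalent samarium through a chair-like six-membered transition state, which sets (8R) 1,3-anti to C10, turns the hemiacetal carbon into the angelate on O10 only and leaves O8 free.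

Step 15
Reactants: 23 O11-silylated precursor
Product: 24 target CNP0105552.1
Conditions: HF·pyridine, pyridine, THF, 0 °C
Reagents that add atoms: none
Why: Fluoride-mediated desilylation under pyridine-buffered, non-basic conditions frees the tertiary C11 alcohol without acyl migration from O10 to O8 or O11 and without opening the oxirane.

Compound list
1 | (R)-(−)-carvone | C=C(C)[C@@H]1CC=C(C)C(=O)C1 | starting material
2 | lithium cross-conjugated dienolate of carvone | C=C(C)[C@@H]1CC=C(C)C(O[Li])=C1 | intermediate
3 | (5S,6S)-6-hydroxy-2-methyl-5-(prop-1-en-2-yl)cyclohex-2-en-1-one | C=C(C)[C@@H]1CC=C(C)C(=O)[C@H]1O | intermediate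
4 | (1R,6S)-3-methyl-2-oxo-6-(prop-1-en-2-yl)cyclohex-3-en-1-yl acetate | C=C(C)[C@@H]1CC=C(C)C(=O)[C@@H]1OC(C)=O | intermediate
5 | (1R,2S,6S)-2-hydroxy-3-methyl-6-(prop-1-en-2-yl)cyclohex-3-en-1-yl acetate | C=C(C)[C@@H]1CC=C(C)[C@H](O)[C@@H]1OC(C)=O | intermediate
6 | all-cis epoxy alcohol, (1R,2R,3R,4S,6S)-2-hydroxy-1-methyl-4-(prop-1-en-2-yl)-7-oxabicyclo[4.1.0]heptan-3-yl acetate | C=C(C)[C@@H]1C[C@@H]2O[C@]2(C)[C@H](O)[C@@H]1OC(C)=O | intermediate
7 | angelic acid | C/C=C(/C)C(=O)O | starting material
8 | angelic 2,4,6-trichlorobenzoic mixed anhydride | C/C=C(/C)C(=O)OC(=O)c1c(Cl)cc(Cl)cc1Cl | intermediate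
9 | C1-acetate C2-angelate epoxide with isopropenyl side chain | C=C(C)[C@@H]1C[C@@H]2O[C@]2(C)[C@H](OC(=O)/C(C)=C\C)[C@@H]1OC(C)=O | intermediate
10 | C8 enal | C=C(C=O)[C@@H]1C[C@@H]2O[C@]2(C)[C@H](OC(=O)/C(C)=C\C)[C@@H]1OC(C)=O | intermediate
11 | C8 allylic alcohol (both epimers) | C=C(C(C)O)[C@@H]1C[C@@H]2O[C@]2(C)[C@H](OC(=O)/C(C)=C\C)[C@@H]1OC(C)=O | intermediate
12 | ring methyl enone (C8 ketone, C9 methyl) | C=C(C(C)=O)[C@@H]1C[C@@H]2O[C@]2(C)[C@H](OC(=O)/C(C)=C\C)[C@@H]1OC(C)=O | intermediate
13 | 2-methylbut-3-en-2-ol | C=CC(C)(C)O | starting material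
14 | triethyl[(2-methylbut-3-en-2-yl)oxy]silane | C=CC(C)(C)O[Si](CC)(CC)CC | intermediate
15 | 3-[2-(triethylsilyloxy)propan-2-yl]-1,2,4-trioxolane | CC[Si](CC)(CC)OC(C)(C)C1OCOO1 | intermediate
16 | 2-methyl-2-(triethylsilyloxy)propanal | O=CC(C)(C)O[Si](CC)(CC)CC | intermediate
17 | diisopinocampheyl enol borinate of 12 | C=C(OB([C@@H]1C[C@@H]2C[C@H]([C@H]1C)C2(C)C)[C@@H]1C[C@@H]2C[C@H]([C@H]1C)C2(C)C)C(=C)[C@@H]1C[C@@H]2O[C@]2(C)[C@H](OC(=O)/C(C)=C\C)[C@@H]1OC(C)=O | intermediate
18 | diisopinocampheylboron aldolate of 19 | C=C(C(=O)C[C@@H](OB([C@@H]1C[C@@H]2C[C@H]([C@H]1C)C2(C)C)[C@@H]1C[C@@H]2C[C@H]([C@H]1C)C2(C)C)C(C)(C)O[Si](CC)(CC)CC)[C@@H]1C[C@@H]2O[C@]2(C)[C@H](OC(=O)/C(C)=C\C)[C@@H]1OC(C)=O | intermediate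
19 | (10R)-β-hydroxy enone | C=C(C(=O)C[C@@H](O)C(C)(C)O[Si](CC)(CC)CC)[C@@H]1C[C@@H]2O[C@]2(C)[C@H](OC(=O)/C(C)=C\C)[C@@H]1OC(C)=O | intermediate
20 | (Z)-2-methylbut-2-en-1-ol | C/C=C(/C)CO | intermediate
21 | (Z)-2-methylbut-2-enal | C/C=C(/C)C=O | intermediate
22 | O10 hemiacetal of 19 with 21 (drawn metal-free) | C=C(C(=O)C[C@@H](OC(O)/C(C)=C\C)C(C)(C)O[Si](CC)(CC)CC)[C@@H]1C[C@@H]2O[C@]2(C)[C@H](OC(=O)/C(C)=C\C)[C@@H]1OC(C)=O | intermediate
23 | (8R,10R)-8-hydroxy-10-angelate, O11-triethylsilyl ether of the target | C=C([C@H](O)C[C@@H](OC(=O)/C(C)=C\C)C(C)(C)O[Si](CC)(CC)CC)[C@@H]1C[C@@H]2O[C@]2(C)[C@H](OC(=O)/C(C)=C\C)[C@@H]1OC(C)=O | intermediate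
24 | CNP0105552.1 | C=C([C@H](O)C[C@@H](OC(=O)/C(C)=C\C)C(C)(C)O)[C@@H]1C[C@@H]2O[C@]2(C)[C@H](OC(=O)/C(C)=C\C)[C@@H]1OC(C)=O | target

Total steps: 15. Longest linear sequence: 11 steps from (R)-carvone (steps 1–8, 11, 14, 15).

Steps most likely to fail

Step 11. Three processes could hurt this step:
- The Re/Si discrimination of the isopinocampheyl ligands with an unsubstituted (methyl ketone) enolate may be only moderate.
- The chloroborane may open the oxirane with chloride before enolisation is complete.
- The free O10 may close onto C14 by oxa-Michael addition during isolation.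

The fallback sets out from 12 and 16 and comes back at 19. It replaces the stoichiometric, preformed chiral boron enolate by a catalytic direct aldol in which no halide Lewis acid is present. A dinuclear zinc complex is made from (S,S)-ProPhenol (10 mol %) and Et2Zn (20 mol %) with 4 Å sieves in THF at 0 °C. It should generate the zinc enolate of the vinyl methyl ketone 12 at one metal and bind the non-enolisable aldehyde 16, used in excess, at the other. This reaction type is known for methyl vinyl ketone donors with alpha-branched aldehydes. No new compound is made on this path (F0).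

Step 14. Hemiacetal formation at the hindered O10 may be slow. That would leave time for Z to E isomerisation of the enal, for retro-aldol cleavage at trivalent samarium, and for reduction of the enone by divalent samarium. The fallback sets out from 19 and comes back at 23, and it separates acylation from reduction. O10 is acylated with mixed anhydride 8, made from 7 as in step 5 (toluene, 60–75 °C), to give the β-angeloyloxy enone F1. The C8 ketone of F1 is then reduced under reagent control by Corey–Bakshi–Shibata reduction ((S)-2-methyl-CBS-oxazaborolidine, catecholborane, toluene, −78 °C). With the branched alkenyl group C7 acting as the large substituent, this should give the (8R) alcohol 23.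

Step 5. Prolonged heating of the hindered hydroxy acetate may allow three side processes: acetyl migration from O1 to O2, attack of carboxylate on the oxirane, and partial Z to E isomerisation of the acyl donor. The fallback sets out from 6 and comes back at 9, and it builds the Z-alkene on the ester instead of transferring it intact. Compound 6 is esterified at 0 °C with 2-[bis(2,2,2-trifluoroethoxy)phosphoryl]propanoic acid (DCC, catalytic DMAP, CH2Cl2) to give the phosphonopropionate ester F2. A Still–Gennari olefination of F2 with acetaldehyde (KN(SiMe3)2, 18-crown-6, THF, −78 °C) should then give the Z-configured angelate 9.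

Further compounds
F0 | step 11 | none | none
F1 | step 14 | (10R)-β-angeloyloxy enone (O10 angelate of 19) | C=C(C(=O)C[C@@H](OC(=O)/C(C)=C\C)C(C)(C)O[Si](CC)(CC)CC)[C@@H]1C[C@@H]2O[C@]2(C)[C@H](OC(=O)/C(C)=C\C)[C@@H]1OC(C)=O
F2 | step 5 | O2 2-[bis(2,2,2-trifluoroethoxy)phosphoryl]propanoate of 6 | C=C(C)[C@@H]1C[C@@H]2O[C@]2(C)[C@H](OC(=O)C(C)P(=O)(OCC(F)(F)F)OCC(F)(F)F)[C@@H]1OC(C)=O
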